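**Retrosynthetic overview**
1. The target is read as an all-cis tetralin: C1 (CH3), C2 (OAc), C3 (CH2), C4 (side chain C11–C15), ring A = benzene C4a–C8a (C6 CH2OAc, C8 OH); configuration (1R,2S,4S,11S).
2. Endgame: selective release of the phenol from a triacetate ← triol ← (1R,2S)-alcohol ← 2-tetralone, by Noyori–Ikariya transfer hydrogenation with dynamic kinetic resolution (C1 epimerisable, C2 from the catalyst).
3. Key disconnection C3–C4, which closes ring B (the only ring formed): light-driven reductive radical cyclisation of an acyclic α-chloroketone inside a flavin-dependent ene-reductase. Enabling feature: C3 is α to the C2 carbonyl (radical site), and the vicinal stereocentres C4/C11 can be written as a trisubstituted olefin C4=C11 on ring A ortho to the C1 chain, so 6-exo attack of C3 on C4 and enzyme-delivered H to C11 create ring B and both stereocentres in one operation.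
4. Chloroketone ← methyl ketone ← Suzuki–Miyaura coupling of an aryl bromide with the alkenyl boronate made from 6-methylhept-5-en-2-one (boron-Wittig).
5. Aryl bromide ← directed ortho-metalation of bis-MOM-protected 3-bromo-5-(hydroxymethyl)phenol between Br and OMOM, opening of cis-2,3-epoxybutane, oxidation.

Key step: step 7

Remark: 3-bromo-5-(hydroxymethyl)phenol is taken as a purchasable building block (otherwise one LiAlH4 reduction of methyl 3-bromo-5-hydroxybenzoate), and the benzylic centre C1 is carried racemic up to the tetralone because it is epimerisable there and is set in step 8.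

**Route**

Step 1
Reactants: 1 3-bromo-5-(hydroxymethyl)phenol
Product: 2 1-bromo-3-(methoxymethoxy)-5-[(methoxymethoxy)methyl]benzene
Conditions: NaH (2.4 equiv), MOMCl (2.4 equiv), THF/DMF, 0 °C to rt
Reagents that add atoms: chloromethyl methyl ether (MOMCl), COCCl
Why: Williamson-type O-alkylation of the phenoxide and the benzylic alkoxide protects both hydroxyls in one operation and installs the aryl OMOM group that directs the metalation of step 2; no stereocentre is formed.

Step 2
Reactants: 2 1-bromo-3-(methoxymethoxy)-5-[(methoxymethoxy)methyl]benzene; 3 cis-2,3-epoxybutane (meso)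
Product: 5 3-[2-bromo-6-(methoxymethoxy)-4-[(methoxymethoxy)methyl]phenyl]butan-2-ol (racemic), via aryllithium 4 (not isolated)
Conditions: LiN(i-Pr)2 (1.1 equiv), THF, −78 °C; then 3, BF3·OEt2, −78 °C; H2O
Reagents that add atoms: none
Why: Directed ortho-metalation followed by BF3-promoted epoxide opening: the amide base (no bromine–lithium exchange) should remove the most acidic ring proton, the one flanked by Br and OMOM, and the aryllithium opens the activated epoxide by SN2 attack; the two new centres form as one racemic relative configuration, which is immaterial because the carbinol is oxidised in step 3 and C1 is reset in step 8.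

Step 3
Reactants: 5 3-[2-bromo-6-(methoxymethoxy)-4-[(methoxymethoxy)methyl]phenyl]butan-2-ol
Product: 6 3-[2-bromo-6-(methoxymethoxy)-4-[(methoxymethoxy)methyl]phenyl]butan-2-one (racemic)
Conditions: Dess–Martin periodinane (1.3 equiv), NaHCO3, CH2Cl2, rt
Reagents that add atoms: none
Why: Dess–Martin oxidation of the secondary alcohol under buffered conditions should give the α-aryl methyl ketone without touching the MOM acetals; the benzylic centre stays racemic.

Step 4
Reactants: 7 6-methylhept-5-en-2-one; 8 bis(4,4,5,5-tetramethyl-1,3,2-dioxaborolan-2-yl)methane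
Product: 10 2-(2,6-dimethylhepta-1,5-dien-1-yl)-4,4,5,5-tetramethyl-1,3,2-dioxaborolane (E/Z mixture), via lithiated diborylmethane 9 (not isolated)
Conditions: lithium 2,2,6,6-tetramethylpiperidide (1.1 equiv), THF, 0 °C; then 7, −78 °C to rt; H2O
Reagents that add atoms: none
Why: Boron-Wittig olefination: the α-diboryl carbanion adds to the ketone and eliminates a borate to give the trisubstituted alkenyl boronate; the E/Z ratio is immaterial because the olefin geometry is erased in the radical step 7.

Step 5
Reactants: 6 3-[2-bromo-6-(methoxymethoxy)-4-[(methoxymethoxy)methyl]phenyl]butan-2-one; 10 2-(2,6-dimethylhepta-1,5-dien-1-yl)-4,4,5,5-tetramethyl-1,3,2-dioxaborolane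
Product: 11 3-[2-(2,6-dimethylhepta-1,5-dien-1-yl)-6-(methoxymethoxy)-4-[(methoxymethoxy)methyl]phenyl]butan-2-one (racemic, E/Z mixture)
Conditions: Pd(OAc)2 (3 mol%), SPhos (6 mol%), K3PO4 (3 equiv), toluene/H2O (10:1), 80 °C
Reagents that add atoms: none
Why: Suzuki–Miyaura coupling: oxidative addition of zerovalent palladium carrying a bulky biaryl phosphine into the ortho-substituted aryl bromide, transmetalation of the alkenyl boronate and reductive elimination should join the two fragments while the ketone and the MOM acetals stay inert; no stereocentre is formed.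

Step 6
Reactants: 11 3-[2-(2,6-dimethylhepta-1,5-dien-1-yl)-6-(methoxymethoxy)-4-[(methoxymethoxy)methyl]phenyl]butan-2-one
Product: 13 1-chloro-3-[2-(2,6-dimethylhepta-1,5-dien-1-yl)-6-(methoxymethoxy)-4-[(methoxymethoxy)methyl]phenyl]butan-2-one (racemic, E/Z mixture), via silyl enol ether 12 (not isolated)
Conditions: LiN(i-Pr)2 (1.2 equiv), Me3SiCl (1.5 equiv), THF, −78 °C (internal quench); pentane filtration; then NCS (1.1 equiv), CH2Cl2, 0 °C
Reagents that add atoms: N-chlorosuccinimide (NCS), O=C1CCC(=O)N1Cl
Why: Kinetic enolate silylation followed by electrophilic α-chlorination of the silyl enol ether: deprotonation should occur at the methyl group and not at the hindered benzylic methine next to the doubly ortho-substituted aryl, and NCS chlorinates the electron-rich enol ether in preference to the two trisubstituted olefins.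

Step 7
Reactants: 13 1-chloro-3-[2-(2,6-dimethylhepta-1,5-dien-1-yl)-6-(methoxymethoxy)-4-[(methoxymethoxy)methyl]phenyl]butan-2-one
Product: 14 (4S)-8-(methoxymethoxy)-6-[(methoxymethoxy)methyl]-1-methyl-4-[(2S)-6-methylhept-5-en-2-yl]-3,4-dihydronaphthalen-2(1H)-one (C1 epimer mixture)
Conditions: flavin mononucleotide-dependent ene-reductase (Old Yellow Enzyme family, variant chosen from a panel, 1–2 mol%), NADP+ (cat.), glucose dehydrogenase, D-glucose (2 equiv), potassium phosphate buffer pH 8 with 15% DMSO, cyan LED (about 500 nm), 25 °C, anaerobic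
Reagents that add atoms: none
Why: Proposed new method: in the active site the reduced flavin cofactor forms a charge-transfer complex with the α-chloroketone, cyan light drives single-electron transfer and loss of chloride to give the C3 α-keto radical, this radical adds to C4 of the ortho olefin, and the tertiary C11 radical so formed is reduced by hydrogen-atom transfer from N5–H of the flavin semiquinone (the cofactor is recharged by NADPH from glucose and glucose dehydrogenase). The closest known reaction type is the light-driven reductive radical cyclisation of α-chloroamides onto alkenes in flavin-dependent ene-reductases (5-exo and 6-exo closures with stereoselective radical termination), together with the ene-reductase hydroalkylation of alkenes by α-halo carbonyl compounds, extended here to a carbocyclic ketone. Ring B (C1–C2–C3–C4–C4a–C8a) closes in the 6-exo-trig mode. C4 is set in the C–C bond-forming event by the olefin face that the protein presents to the radical and C11 by the face-selective hydrogen-atom transfer from the flavin, so both are under enzyme control and the E/Z mixture should converge because the olefin geometry is lost in the C11 radical; C1 stays epimerisable and is set in step 8. The step needs 6-exo attack at C4 instead of 7-endo attack at C11, and cyclisation faster than premature reduction of the C3 radical: the two ortho substituents twist the olefin out of the plane of ring A so that it reacts as an unconjugated trisubstituted alkene whose less substituted terminus is C4 and whose adduct radical is tertiary, the three-atom tether from C8a places C3 over C4, the remote C14=C15 olefin is out of reach, and the OMOM group on O8 prevents O-alkylation by the chloroketone. The variant that gives the (4S,11S) product has to be found by screening a panel of ene-reductases.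

Step 8
Reactants: 14 (4S)-8-(methoxymethoxy)-6-[(methoxymethoxy)methyl]-1-methyl-4-[(2S)-6-methylhept-5-en-2-yl]-3,4-dihydronaphthalen-2(1H)-one
Product: 15 (1R,2S,4S)-8-(methoxymethoxy)-6-[(methoxymethoxy)methyl]-1-methyl-4-[(2S)-6-methylhept-5-en-2-yl]-1,2,3,4-tetrahydronaphthalen-2-ol
Conditions: RuCl(p-cymene)[(S,S)-TsDPEN] (1 mol%), HCO2H/Et3N (5:2), CH2Cl2, 30 °C
Reagents that add atoms: none
Why: Noyori–Ikariya asymmetric transfer hydrogenation with dynamic kinetic resolution: the amine equilibrates the acidic benzylic C1 epimers through the enol, and the chiral ruthenium hydride should reduce the (1R) epimer preferentially, delivering hydride to C2 on the face opposite to the C1 methyl and the C4 side chain (also the substrate's own preference), so that C1 (R) and C2 (S) are set together in the all-cis array while the olefins stay untouched; the (S,S) ligand is assigned by analogy with aryl alkyl ketones, and its antipode is used if the sense proves reversed.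

Step 9
Reactants: 15 (1R,2S,4S)-8-(methoxymethoxy)-6-[(methoxymethoxy)methyl]-1-methyl-4-[(2S)-6-methylhept-5-en-2-yl]-1,2,3,4-tetrahydronaphthalen-2-ol
Product: 16 (1R,2S,4S)-6-(hydroxymethyl)-1-methyl-4-[(2S)-6-methylhept-5-en-2-yl]-1,2,3,4-tetrahydronaphthalene-2,8-diol
Conditions: ZnBr2 (2 equiv), n-PrSH (4 equiv), CH2Cl2, 0 °C, 15 min
Reagents that add atoms: none
Why: Lewis acid-assisted thiolytic cleavage of both MOM acetals (ZnBr2 activates the acetal oxygen and the thiol captures the methoxymethyl cation) should free the phenol and the benzylic alcohol under conditions mild enough for the trisubstituted olefin and all stereocentres.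

Step 10
Reactants: 16 (1R,2S,4S)-6-(hydroxymethyl)-1-methyl-4-[(2S)-6-methylhept-5-en-2-yl]-1,2,3,4-tetrahydronaphthalene-2,8-diol
Product: 17 (1R,2S,4S)-6-(acetoxymethyl)-1-methyl-4-[(2S)-6-methylhept-5-en-2-yl]-1,2,3,4-tetrahydronaphthalene-2,8-diyl diacetate
Conditions: Ac2O (6 equiv), pyridine, DMAP (10 mol%), CH2Cl2, rt
Reagents that add atoms: acetic anhydride, CC(=O)OC(C)=O
Why: DMAP-catalysed acetylation should esterify the primary, the secondary and the phenolic hydroxyl alike; no stereocentre is affected.

Step 11
Reactants: 17 (1R,2S,4S)-6-(acetoxymethyl)-1-methyl-4-[(2S)-6-methylhept-5-en-2-yl]-1,2,3,4-tetrahydronaphthalene-2,8-diyl diacetate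
Product: 18 (1R,2S,4S)-6-(acetoxymethyl)-8-hydroxy-1-methyl-4-[(2S)-6-methylhept-5-en-2-yl]-1,2,3,4-tetrahydronaphthalen-2-yl acetate (CNP0210401.2)
Conditions: pyrrolidine (1.2 equiv), CH2Cl2, 0 °C to rt
Reagents that add atoms: none
Why: Chemoselective aminolysis of an aryl acetate: the phenolic ester (phenoxide leaving group) should be cleaved by the secondary amine much faster than the two alkyl acetates, which releases the C8 phenol and leaves the target.

**Compound list**
1 | 3-bromo-5-(hydroxymethyl)phenol | OCc1cc(O)cc(Br)c1 | starting material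
2 | 1-bromo-3-(methoxymethoxy)-5-[(methoxymethoxy)methyl]benzene | COCOCc1cc(OCOC)cc(Br)c1 | intermediate
3 | cis-2,3-epoxybutane (meso, (2R,3S)-2,3-dimethyloxirane) | C[C@H]1[C@@H](C)O1 | starting material
4 | [2-bromo-6-(methoxymethoxy)-4-[(methoxymethoxy)methyl]phenyl]lithium | [Li]c1c(Br)cc(COCOC)cc1OCOC | intermediate (not isolated)
5 | 3-[2-bromo-6-(methoxymethoxy)-4-[(methoxymethoxy)methyl]phenyl]butan-2-ol, racemic | CC(O)C(C)c1c(Br)cc(COCOC)cc1OCOC | intermediate
6 | 3-[2-bromo-6-(methoxymethoxy)-4-[(methoxymethoxy)methyl]phenyl]butan-2-one, racemic | CC(=O)C(C)c1c(Br)cc(COCOC)cc1OCOC | intermediate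
7 | 6-methylhept-5-en-2-one | CC(=O)CCC=C(C)C | starting material
8 | bis(4,4,5,5-tetramethyl-1,3,2-dioxaborolan-2-yl)methane | CC1(C)OB(CB2OC(C)(C)C(C)(C)O2)OC1(C)C | starting material
9 | [bis(4,4,5,5-tetramethyl-1,3,2-dioxaborolan-2-yl)methyl]lithium | [Li]C(B1OC(C)(C)C(C)(C)O1)B1OC(C)(C)C(C)(C)O1 | intermediate (not isolated)
10 | 2-(2,6-dimethylhepta-1,5-dien-1-yl)-4,4,5,5-tetramethyl-1,3,2-dioxaborolane, E/Z mixture | CC(C)=CCCC(C)=CB1OC(C)(C)C(C)(C)O1 | intermediate
11 | 3-[2-(2,6-dimethylhepta-1,5-dien-1-yl)-6-(methoxymethoxy)-4-[(methoxymethoxy)methyl]phenyl]butan-2-one, racemic, E/Z mixture | CC(=O)C(C)c1c(C=C(C)CCC=C(C)C)cc(COCOC)cc1OCOC | intermediate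
12 | [3-[2-(2,6-dimethylhepta-1,5-dien-1-yl)-6-(methoxymethoxy)-4-[(methoxymethoxy)methyl]phenyl]but-1-en-2-yl]oxy(trimethyl)silane | C=C(O[Si](C)(C)C)C(C)c1c(C=C(C)CCC=C(C)C)cc(COCOC)cc1OCOC | intermediate (not isolated)
13 | 1-chloro-3-[2-(2,6-dimethylhepta-1,5-dien-1-yl)-6-(methoxymethoxy)-4-[(methoxymethoxy)methyl]phenyl]butan-2-one, racemic, E/Z mixture | ClCC(=O)C(C)c1c(C=C(C)CCC=C(C)C)cc(COCOC)cc1OCOC | intermediate
14 | (4S)-8-(methoxymethoxy)-6-[(methoxymethoxy)methyl]-1-methyl-4-[(2S)-6-methylhept-5-en-2-yl]-3,4-dihydronaphthalen-2(1H)-one, C1 epimer mixture | COCOCc1cc(OCOC)c2c(c1)[C@H]([C@@H](C)CCC=C(C)C)CC(=O)C2C | intermediate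
15 | (1R,2S,4S)-8-(methoxymethoxy)-6-[(methoxymethoxy)methyl]-1-methyl-4-[(2S)-6-methylhept-5-en-2-yl]-1,2,3,4-tetrahydronaphthalen-2-ol | COCOCc1cc(OCOC)c2c(c1)[C@H]([C@@H](C)CCC=C(C)C)C[C@H](O)[C@@H]2C | intermediate
16 | (1R,2S,4S)-6-(hydroxymethyl)-1-methyl-4-[(2S)-6-methylhept-5-en-2-yl]-1,2,3,4-tetrahydronaphthalene-2,8-diol | OCc1cc(O)c2c(c1)[C@H]([C@@H](C)CCC=C(C)C)C[C@H](O)[C@@H]2C | intermediate
17 | (1R,2S,4S)-6-(acetoxymethyl)-1-methyl-4-[(2S)-6-methylhept-5-en-2-yl]-1,2,3,4-tetrahydronaphthalene-2,8-diyl diacetate | CC(=O)OCc1cc(OC(C)=O)c2c(c1)[C@H]([C@@H](C)CCC=C(C)C)C[C@H](OC(C)=O)[C@@H]2C | intermediate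
18 | (1R,2S,4S)-6-(acetoxymethyl)-8-hydroxy-1-methyl-4-[(2S)-6-methylhept-5-en-2-yl]-1,2,3,4-tetrahydronaphthalen-2-yl acetate (CNP0210401.2) | CC(=O)OCc1cc(O)c2c(c1)[C@H]([C@@H](C)CCC=C(C)C)C[C@H](OC(C)=O)[C@@H]2C | target

**Step count and risks**
Total step count: 11. Longest linear sequence: 10 steps (steps 1–3 and 5–11, from compound 1); step 4 is the side branch.

Steps most likely to fail:

1. Step 7 (Proposed new method). What may go wrong: hydrogen-atom transfer to the C3 radical before cyclisation (hydrodehalogenation back to the methyl ketone), 7-endo closure, poor binding of the lipophilic substrate, acceptance of only one C1 enantiomer of the substrate, or insufficient facial control at C4 and C11. Fallback (known chemistry, sets out from 2 and returns at 14): ortho-lithiation of 2 (LiN(i-Pr)2, −78 °C) and quenching with hexachloroethane would give 1-bromo-2-chloro-3-(methoxymethoxy)-5-[(methoxymethoxy)methyl]benzene F1. Bromine–lithium exchange (n-BuLi, −100 °C, B(Oi-Pr)3 present, acidic work-up) would give [2-chloro-3-(methoxymethoxy)-5-[(methoxymethoxy)methyl]phenyl]boronic acid F2. In parallel, (S)-2,6-dimethylhept-5-enal F3, available from (S)-citronellal by the known one-carbon oxidative degradation, would be olefinated with dimethyl (2-oxobutyl)phosphonate (Horner–Wadsworth–Emmons, LiCl, i-Pr2NEt) to (S,E)-6,10-dimethylundeca-4,9-dien-3-one F4. Rhodium-catalysed asymmetric 1,4-addition of F2 to F4 ([Rh(cod)Cl]2, BINAP enantiomer chosen for the 5S adduct, KOH, dioxane/H2O) would give (5S,6S)-5-[2-chloro-3-(methoxymethoxy)-5-[(methoxymethoxy)methyl]phenyl]-6,10-dimethylundec-9-en-3-one F5; C4 comes from the catalyst and C11 from citronellal. Palladium-catalysed intramolecular ketone α-arylation (Pd2(dba)3, XPhos, NaOt-Bu, toluene, 80 °C) then closes the C1–C8a bond and delivers 14.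

2. Step 8. What may go wrong: mismatched double stereodifferentiation between catalyst and the C4 centre, or C1 epimerisation slower than reduction, so that the (1S,2R) series accumulates. Fallback (sets out from 14 and returns at 15): substrate-controlled reduction with LiBH(s-Bu)3 (L-Selectride), THF, −78 °C, adds hydride anti to the C1 methyl in both C1 epimers. It should give 15 together with (1S,2R,4S)-8-(methoxymethoxy)-6-[(methoxymethoxy)methyl]-1-methyl-4-[(2S)-6-methylhept-5-en-2-yl]-1,2,3,4-tetrahydronaphthalen-2-ol F6. The two are diastereomers and separable on silica; F6 is re-oxidised with Dess–Martin periodinane to the epimerisable ketone 14 and recycled.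

3. Step 2. What may go wrong: loss of LiBr from the ortho-bromo aryllithium (aryne formation) or sluggish SN2 opening of the internal epoxide by the hindered nucleophile. Fallback (sets out from 2 and returns at 6): the aryllithium 4 is instead reacted with propylene oxide and BF3·OEt2 at −78 °C (attack at the unhindered CH2) to give 1-[2-bromo-6-(methoxymethoxy)-4-[(methoxymethoxy)methyl]phenyl]propan-2-ol F7. Dess–Martin oxidation gives 1-[2-bromo-6-(methoxymethoxy)-4-[(methoxymethoxy)methyl]phenyl]propan-2-one F8. Methylation at its more acidic benzylic position (NaH, MeI, THF, 0 °C) then introduces the C1 methyl and gives 6.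

Further compounds
F1 | step 7 | 1-bromo-2-chloro-3-(methoxymethoxy)-5-[(methoxymethoxy)methyl]benzene | COCOCc1cc(Br)c(Cl)c(OCOC)c1
F2 | step 7 | [2-chloro-3-(methoxymethoxy)-5-[(methoxymethoxy)methyl]phenyl]boronic acid | COCOCc1cc(B(O)O)c(Cl)c(OCOC)c1
F3 | step 7 | (S)-2,6-dimethylhept-5-enal | O=C[C@@H](C)CCC=C(C)C
F4 | step 7 | (S,E)-6,10-dimethylundeca-4,9-dien-3-one | CCC(=O)/C=C/[C@@H](C)CCC=C(C)C
F5 | step 7 | (5S,6S)-5-[2-chloro-3-(methoxymethoxy)-5-[(methoxymethoxy)methyl]phenyl]-6,10-dimethylundec-9-en-3-one | CCC(=O)C[C@H](c1cc(COCOC)cc(OCOC)c1Cl)[C@@H](C)CCC=C(C)C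
F6 | step 8 | (1S,2R,4S)-8-(methoxymethoxy)-6-[(methoxymethoxy)methyl]-1-methyl-4-[(2S)-6-methylhept-5-en-2-yl]-1,2,3,4-tetrahydronaphthalen-2-ol | COCOCc1cc(OCOC)c2c(c1)[C@H]([C@@H](C)CCC=C(C)C)C[C@@H](O)[C@H]2C
F7 | step 2 | 1-[2-bromo-6-(methoxymethoxy)-4-[(methoxymethoxy)methyl]phenyl]propan-2-ol | CC(O)Cc1c(Br)cc(COCOC)cc1OCOC
F8 | step 2 | 1-[2-bromo-6-(methoxymethoxy)-4-[(methoxymethoxy)methyl]phenyl]propan-2-one | CC(=O)Cc1c(Br)cc(COCOC)cc1OCOC
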